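**Plan**

1. Chain numbering: C‑1 (lactone C=O) to C‑20 (terminal CH2OH). Retrosynthetic cuts, in order: the two O–Si bonds; C‑3–CH2OH (Stille); C‑2–C‑3 and the O–C‑1 acyl bond (Dieckmann closure of an α‑acetoxy ester); C‑5–C‑6 (alkenyl metal + glycidic ester); C‑12–C‑13 (fragment union); C‑7–C‑8 (carbomagnesiation of propargyl alcohol).
2. Enabling feature: C‑12–C‑13 is the central σ‑bond of the 1,5‑diene C‑10=C‑11(CH3)–C‑12H2–C‑13H2–C‑14=C‑15(CH3). Both atoms are primary allylic carbons that are electrophiles as their halides. No ring takes part: the butenolide (ring O, C‑1 to C‑4) lies eight bonds away and is built later.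
3. The two like‑polarity carbons are joined by reversing the polarity of C‑13 (allylic chloride → allylbarium), which attacks the C‑12 allylic bromide α,α′; no auxiliary group has to be removed afterwards.
4. Forward order: C‑6–C‑12 piece (alkenyl iodide at C‑6, bromide at C‑12; steps 1–4); C‑13–C‑20 piece (steps 5–6); union (step 7); C‑3–C‑5 from a glycidic ester, C‑1/C‑2 from an acetyl group; the only ring closed by Dieckmann condensation; C‑3 hydroxymethyl by Stille coupling; desilylation.
5. Stereochemistry: C‑4 (R) comes unchanged from methyl (R)‑glycidate. 14E comes from geranyl chloride; 10E and 18E from E‑selective SeO2 oxidations; 6Z from anti‑carbomagnesiation/iodinolysis. All olefin geometries are retained in the coupling.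

Key step: step 7

Remark: 5‑bromo‑2‑methylpent‑2‑ene, propargyl alcohol, geranyl chloride, methyl (2R)‑glycidate and (tributylstannyl)methanol are taken as commercial. TBS = tert‑butyldimethylsilyl. "Side chain A" = (2Z,6E,10E,14E)‑16‑(TBS‑oxy)‑3‑[(TBS‑oxy)methyl]‑7,11,15‑trimethylhexadeca‑2,6,10,14‑tetraen‑1‑yl.

**Route**

Step 1
Reactants: 1 5-bromo-2-methylpent-2-ene; 2 prop-2-yn-1-ol
Product: 5 (2Z)-3-iodo-2-(4-methylpent-3-en-1-yl)prop-2-en-1-ol, via homoprenylmagnesium bromide 3 (not isolated), via chelated alkenylmagnesium alkoxide 4 (not isolated)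
Conditions: Mg, THF, rt (gives 3, 2.5 equiv); 2, CuI (10 mol%), Et2O–THF, −10 °C → rt; then I2, THF, −40 → 0 °C
Reagents that add atoms: iodine, II
Why: Copper-catalysed anti-carbomagnesiation of the magnesium alkoxide of a propargylic alcohol (carbometalation through a five-membered O–Mg chelate) should put the alkyl group on the internal carbon and magnesium on the terminal carbon cis to CH2O, and iodinolysis with retention should give the (Z)-iodide, which fixes the geometry of the hydroxymethyl-bearing olefin (6Z).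

Step 2
Reactants: 5 (2Z)-3-iodo-2-(4-methylpent-3-en-1-yl)prop-2-en-1-ol
Product: 6 tert-butyl{[(2Z)-3-iodo-2-(4-methylpent-3-en-1-yl)prop-2-en-1-yl]oxy}dimethylsilane
Conditions: TBSCl, imidazole, CH2Cl2, 0 °C → rt
Reagents that add atoms: tert-butyldimethylsilyl chloride, CC(C)(C)[Si](C)(C)Cl
Why: Routine silylation of a primary allylic alcohol, needed because the free hydroxyl would quench the organometallic reagents of steps 7 and 8.

Step 3
Reactants: 6 tert-butyl{[(2Z)-3-iodo-2-(4-methylpent-3-en-1-yl)prop-2-en-1-yl]oxy}dimethylsilane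
Product: 7 (2E,6Z)-6-[(TBS-oxy)methyl]-7-iodo-2-methylhepta-2,6-dien-1-ol
Conditions: SeO2 (0.3 equiv), t-BuOOH (3 equiv, decane), salicylic acid (10 mol%), CH2Cl2, rt
Reagents that add atoms: tert-butyl hydroperoxide, CC(C)(C)OO (terminal source of the oxygen atom); selenium dioxide, O=[Se]=O (catalytic oxygen-transfer agent)
Why: Riley oxidation (ene reaction, then [2,3]-sigmatropic shift) should hydroxylate the (E)-methyl group of the electron-rich isopropylidene terminus, the other olefin being deactivated by iodine and the allylic silyloxy group; this sets 10E.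

Step 4
Reactants: 7 (2E,6Z)-6-[(TBS-oxy)methyl]-7-iodo-2-methylhepta-2,6-dien-1-ol
Product: 8 (1Z,5E)-7-bromo-1-iodo-6-methyl-2-[(TBS-oxy)methyl]hepta-1,5-diene
Conditions: CBr4, PPh3, CH2Cl2, −20 → 0 °C
Reagents that add atoms: carbon tetrabromide, BrC(Br)(Br)Br
Why: Appel reaction; SN2 displacement at the primary allylic carbon should give the bromide without touching the olefin geometries or the alkenyl iodide.

Step 5
Reactants: 9 geranyl chloride, (2E)-1-chloro-3,7-dimethylocta-2,6-diene
Product: 10 (2E,6E)-8-chloro-2,6-dimethylocta-2,6-dien-1-ol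
Conditions: SeO2 (0.3 equiv), t-BuOOH (3 equiv, decane), salicylic acid (10 mol%), CH2Cl2, rt
Reagents that add atoms: tert-butyl hydroperoxide, CC(C)(C)OO (terminal source of the oxygen atom); selenium dioxide, O=[Se]=O (catalytic oxygen-transfer agent)
Why: Riley oxidation should again act on the (E)-methyl of the distal, more electron-rich olefin (the 2,3-olefin is deactivated by the allylic chlorine), setting 18E while the allylic chloride survives.

Step 6
Reactants: 10 (2E,6E)-8-chloro-2,6-dimethylocta-2,6-dien-1-ol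
Product: 11 tert-butyl{[(2E,6E)-8-chloro-2,6-dimethylocta-2,6-dien-1-yl]oxy}dimethylsilane
Conditions: TBSOTf, 2,6-lutidine, CH2Cl2, −78 °C
Reagents that add atoms: tert-butyldimethylsilyl trifluoromethanesulfonate, CC(C)(C)[Si](C)(C)OS(=O)(=O)C(F)(F)F
Why: Silylation with a non-nucleophilic base at low temperature should protect the alcohol without N-alkylation of the base by the allylic chloride.

Step 7
Reactants: 11 tert-butyl{[(2E,6E)-8-chloro-2,6-dimethylocta-2,6-dien-1-yl]oxy}dimethylsilane; 8 (1Z,5E)-7-bromo-1-iodo-6-methyl-2-[(TBS-oxy)methyl]hepta-1,5-diene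
Product: 13 (2E,6E,10E,14Z)-1-(TBS-oxy)-14-[(TBS-oxy)methyl]-15-iodo-2,6,10-trimethylpentadeca-2,6,10,14-tetraene, via allylbarium chloride 12 (not isolated)
Conditions: BaI2 (1.0 equiv), freshly prepared lithium biphenylide (2.0 equiv), THF, rt (activated barium); 11 (1.1 equiv), −78 °C, 30 min; then 8 (0.7 equiv), THF, −78 °C
Reagents that add atoms: none
Why: Activated barium inserts into the allylic C–Cl bond of 11 at −78 °C to give allylbarium chloride 12, which at this temperature keeps its (E) geometry without 1,3-metallotropic scrambling and then displaces bromide from 8 by SN2 attack through its α-carbon, so that two carbons that are both electrophilic as halides are joined after polarity reversal of one. The closest known reaction type is the α,α′-selective cross-coupling of allylic barium reagents with allylic halides used for head-to-tail extension of oligoprenyl chains. No ring is closed and no stereocentre is formed. The step needs α- over γ-attack in the nucleophile, SN2 over SN2′ in the electrophile and retention of both (E)-olefins: barium sits on and reacts at the unsubstituted allyl terminus, and the CH2Br carbon of 8 is far less hindered than its trisubstituted γ-carbon. Chemoselectivity over the alkenyl iodide should follow from the unfavourable exchange of a stabilised allyl anion for an alkenyl anion, provided no free barium remains when 8 is added (hence the slight excess of 11 over barium).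

Step 8
Reactants: 13 (2E,6E,10E,14Z)-1-(TBS-oxy)-14-[(TBS-oxy)methyl]-15-iodo-2,6,10-trimethylpentadeca-2,6,10,14-tetraene; 14 methyl (2R)-oxirane-2-carboxylate (methyl (R)-glycidate)
Product: 17 methyl (2R,4Z,8E,12E,16E)-18-(TBS-oxy)-5-[(TBS-oxy)methyl]-2-hydroxy-9,13,17-trimethyloctadeca-4,8,12,16-tetraenoate, via alkenyllithium 15 (not isolated), via alkenylmagnesium bromide 16 (not isolated)
Conditions: t-BuLi (2.05 equiv), Et2O, −78 °C; MgBr2·OEt2 (1.1 equiv), −78 → −40 °C; CuI (15 mol%), 14 (1.5 equiv), THF, −40 → −20 °C; aqueous work-up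
Reagents that add atoms: none
Why: Iodine–lithium exchange with retention of olefin geometry, transmetalation to magnesium and copper-catalysed SN2 opening of the glycidic ester at its unsubstituted C-3 (epoxide opening by an alkenyl cuprate) should give the α-hydroxy ester; the (R) centre is carried over untouched from 14 and becomes C-4 of the target.

Step 9
Reactants: 17 methyl (2R,4Z,8E,12E,16E)-18-(TBS-oxy)-5-[(TBS-oxy)methyl]-2-hydroxy-9,13,17-trimethyloctadeca-4,8,12,16-tetraenoate
Product: 18 methyl (2R,4Z,8E,12E,16E)-2-acetoxy-18-(TBS-oxy)-5-[(TBS-oxy)methyl]-9,13,17-trimethyloctadeca-4,8,12,16-tetraenoate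
Conditions: Ac2O, pyridine, DMAP (cat.), CH2Cl2, 0 °C → rt
Reagents that add atoms: acetic anhydride, CC(=O)OC(C)=O
Why: Routine O-acetylation; the acetyl group supplies C-1 and C-2 of the future lactone.

Step 10
Reactants: 18 methyl (2R,4Z,8E,12E,16E)-2-acetoxy-18-(TBS-oxy)-5-[(TBS-oxy)methyl]-9,13,17-trimethyloctadeca-4,8,12,16-tetraenoate
Product: 19 (5R)-4-hydroxy-5-(side chain A)furan-2(5H)-one (5-substituted tetronic acid)
Conditions: LiHMDS (3 equiv), THF, −78 → −20 °C; aq. HCl work-up
Reagents that add atoms: none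
Why: Dieckmann condensation (5-exo-trig attack of the acetate enolate on the methyl ester) should close the only ring as the tetronic acid; kinetic deprotonation of the acetyl CH3 at −78 °C should leave the stereocentre untouched.

Step 11
Reactants: 19 (5R)-4-hydroxy-5-(side chain A)furan-2(5H)-one
Product: 20 (2R)-5-oxo-2-(side chain A)-2,5-dihydrofuran-3-yl trifluoromethanesulfonate
Conditions: Tf2O, i-Pr2NEt, CH2Cl2, −78 °C
Reagents that add atoms: trifluoromethanesulfonic anhydride, O=S(=O)(OS(=O)(=O)C(F)(F)F)C(F)(F)F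
Why: O-Sulfonylation of the vinylogous acid should give the enol triflate, a standard electrophile for palladium coupling, at a temperature at which the buffered polyene is inert.

Step 12
Reactants: 20 (2R)-5-oxo-2-(side chain A)-2,5-dihydrofuran-3-yl trifluoromethanesulfonate
Product: 21 (5R)-4-(hydroxymethyl)-5-(side chain A)furan-2(5H)-one (bis-TBS ether of hippolide F)
Conditions: Bu3SnCH2OH (1.5 equiv), Pd(PPh3)4 (5 mol%), LiCl (3 equiv), 1,4-dioxane, 80 °C
Reagents that add atoms: (tributylstannyl)methanol, CCCC[Sn](CCCC)(CCCC)CO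
Why: Stille coupling of an enol triflate, in which the α-oxygenated CH2OH group transfers in preference to butyl, should install the C-3 hydroxymethyl group under neutral conditions that do not affect the γ-stereocentre.

Step 13
Reactants: 21 (5R)-4-(hydroxymethyl)-5-(side chain A)furan-2(5H)-one
Product: 22 hippolide F, (5R)-4-(hydroxymethyl)-5-[(2Z,6E,10E,14E)-16-hydroxy-3-(hydroxymethyl)-7,11,15-trimethylhexadeca-2,6,10,14-tetraen-1-yl]furan-2(5H)-one
Conditions: HF·pyridine, pyridine, THF, 0 °C → rt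
Reagents that add atoms: none
Why: Buffered, non-basic fluoride desilylation should free both primary allylic alcohols without γ-deprotonation (racemisation) of the butenolide.

**Compound list**

1 | 5-bromo-2-methylpent-2-ene | CC(C)=CCCBr | starting material
2 | prop-2-yn-1-ol | OCC#C | starting material
3 | (4-methylpent-3-en-1-yl)magnesium bromide | CC(C)=CCC[Mg]Br | intermediate (not isolated)
4 | bromomagnesium (2Z)-3-(bromomagnesio)-2-(4-methylpent-3-en-1-yl)prop-2-en-1-olate | Br[Mg]OC/C(CCC=C(C)C)=C\[Mg]Br | intermediate (not isolated)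
5 | (2Z)-3-iodo-2-(4-methylpent-3-en-1-yl)prop-2-en-1-ol | CC(C)=CCC/C(=C/I)CO | intermediate
6 | tert-butyl{[(2Z)-3-iodo-2-(4-methylpent-3-en-1-yl)prop-2-en-1-yl]oxy}dimethylsilane | CC(C)=CCC/C(=C/I)CO[Si](C)(C)C(C)(C)C | intermediate
7 | (2E,6Z)-6-[(TBS-oxy)methyl]-7-iodo-2-methylhepta-2,6-dien-1-ol | OC/C(C)=C/CC/C(=C/I)CO[Si](C)(C)C(C)(C)C | intermediate
8 | (1Z,5E)-7-bromo-1-iodo-6-methyl-2-[(TBS-oxy)methyl]hepta-1,5-diene | BrC/C(C)=C/CC/C(=C/I)CO[Si](C)(C)C(C)(C)C | intermediate
9 | geranyl chloride, (2E)-1-chloro-3,7-dimethylocta-2,6-diene | CC(C)=CCC/C(C)=C/CCl | starting material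
10 | (2E,6E)-8-chloro-2,6-dimethylocta-2,6-dien-1-ol | OC/C(C)=C/CC/C(C)=C/CCl | intermediate
11 | tert-butyl{[(2E,6E)-8-chloro-2,6-dimethylocta-2,6-dien-1-yl]oxy}dimethylsilane | CC(C)(C)[Si](C)(C)OC/C(C)=C/CC/C(C)=C/CCl | intermediate
12 | chloro[(2E,6E)-8-(TBS-oxy)-3,7-dimethylocta-2,6-dien-1-yl]barium | CC(C)(C)[Si](C)(C)OC/C(C)=C/CC/C(C)=C/C[Ba]Cl | intermediate (not isolated)
13 | (2E,6E,10E,14Z)-1-(TBS-oxy)-14-[(TBS-oxy)methyl]-15-iodo-2,6,10-trimethylpentadeca-2,6,10,14-tetraene | CC(C)(C)[Si](C)(C)OC/C(C)=C/CC/C(C)=C/CC/C(C)=C/CC/C(=C/I)CO[Si](C)(C)C(C)(C)C | intermediate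
14 | methyl (2R)-oxirane-2-carboxylate | COC(=O)[C@H]1CO1 | starting material
15 | alkenyllithium from 13 (Li in place of I, geometry retained) | CC(C)(C)[Si](C)(C)OC/C(C)=C/CC/C(C)=C/CC/C(C)=C/CC/C(=C/[Li])CO[Si](C)(C)C(C)(C)C | intermediate (not isolated)
16 | alkenylmagnesium bromide from 15 | CC(C)(C)[Si](C)(C)OC/C(C)=C/CC/C(C)=C/CC/C(C)=C/CC/C(=C/[Mg]Br)CO[Si](C)(C)C(C)(C)C | intermediate (not isolated)
17 | methyl (2R,4Z,8E,12E,16E)-18-(TBS-oxy)-5-[(TBS-oxy)methyl]-2-hydroxy-9,13,17-trimethyloctadeca-4,8,12,16-tetraenoate | CC(C)(C)[Si](C)(C)OC/C(C)=C/CC/C(C)=C/CC/C(C)=C/CC/C(=C/C[C@@H](O)C(=O)OC)CO[Si](C)(C)C(C)(C)C | intermediate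
18 | methyl (2R,4Z,8E,12E,16E)-2-acetoxy-18-(TBS-oxy)-5-[(TBS-oxy)methyl]-9,13,17-trimethyloctadeca-4,8,12,16-tetraenoate | CC(C)(C)[Si](C)(C)OC/C(C)=C/CC/C(C)=C/CC/C(C)=C/CC/C(=C/C[C@@H](OC(C)=O)C(=O)OC)CO[Si](C)(C)C(C)(C)C | intermediate
19 | (5R)-4-hydroxy-5-(side chain A)furan-2(5H)-one | CC(C)(C)[Si](C)(C)OC/C(C)=C/CC/C(C)=C/CC/C(C)=C/CC/C(=C/C[C@H]1OC(=O)C=C1O)CO[Si](C)(C)C(C)(C)C | intermediate
20 | (2R)-5-oxo-2-(side chain A)-2,5-dihydrofuran-3-yl trifluoromethanesulfonate | CC(C)(C)[Si](C)(C)OC/C(C)=C/CC/C(C)=C/CC/C(C)=C/CC/C(=C/C[C@H]1OC(=O)C=C1OS(=O)(=O)C(F)(F)F)CO[Si](C)(C)C(C)(C)C | intermediate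
21 | (5R)-4-(hydroxymethyl)-5-(side chain A)furan-2(5H)-one | CC(C)(C)[Si](C)(C)OC/C(C)=C/CC/C(C)=C/CC/C(C)=C/CC/C(=C/C[C@H]1OC(=O)C=C1CO)CO[Si](C)(C)C(C)(C)C | intermediate
22 | hippolide F | C/C(=C\CC/C(C)=C/CC/C(C)=C/CC/C(=C/C[C@H]1OC(=O)C=C1CO)CO)CO | target

**Step count**

Total: 13 steps. Longest linear sequence: 11 steps (1–4, then 7–13, from 5-bromo-2-methylpent-2-ene).

**Steps most likely to fail**

Step 7. What may go wrong: electron transfer or halogen–metal exchange at the alkenyl iodide by residual barium, Wurtz-type homocoupling, and loss of α,α′-regiocontrol. The fallback uses sulfone-anion umpolung with the iodide masked; it sets out from 7 and 11 and returns at 13. Compound 7 is stannylated (hexabutylditin, Pd(PPh3)4, toluene, 80 °C) to the alkenylstannane alcohol F1, which is converted (MsCl, Et3N; then LiBr, THF) into the allylic bromide F2. Compound 11 and sodium benzenesulfinate (DMF, rt) give the allylic phenyl sulfone F3. Its lithio derivative (n-BuLi, THF–DMPU, −78 °C) is alkylated by F2 at the sulfonyl-bearing carbon to give the coupled sulfone F4. Palladium-catalysed hydride desulfonylation (PdCl2(dppp), LiBHEt3, THF, 0 °C) gives the pentadecatetraenyl stannane F5, and iododestannylation (I2, CH2Cl2, 0 °C) returns 13.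

Step 12. What may go wrong: slow transfer of the sp3 hydroxymethyl group from tin, so that hydrolysis or reduction of the enol triflate and butyl transfer compete. The fallback introduces the hydroxymethyl carbon before ring closure; it sets out from 17 and returns at 21. Compound 17 is converted (MeNHOMe·HCl, i-PrMgCl, THF, −20 °C) into the α-hydroxy Weinreb amide F6. Tributyl{[(4-methoxybenzyl)oxy]methyl}stannane F7 (from (tributylstannyl)methanol, NaH and 4-methoxybenzyl chloride) is transmetalated with n-BuLi, and the alkoxymethyllithium (excess, THF, −78 °C) adds to F6 to give the α-hydroxy ketone F8. Ketenylidenetriphenylphosphorane (toluene, 80 °C) acylates the hydroxyl group and closes the ring by intramolecular Wittig olefination of the ketone, giving the PMB-protected butenolide F9. DDQ (CH2Cl2–pH 7 buffer) removes the PMB group and returns 21.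

Step 10. What may go wrong: enolisation at the stereogenic α-carbon instead of the acetyl group, leading to partial racemisation or acyl migration. The fallback is a base-free ring closure; it sets out from 17 and returns at 19. Transesterification of 17 with allyl alcohol (Ti(OiPr)4 cat., toluene, 80 °C) gives the allyl α-hydroxy ester F10. Ketenylidenetriphenylphosphorane (THF, 60 °C) adds the hydroxyl group and closes the ring by intramolecular Wittig reaction on the ester carbonyl, giving the allyl tetronate F11. Pd(PPh3)4/morpholine (THF, rt) removes the allyl group and returns 19.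

Further compounds

F1 | step 7 | (2E,6Z)-6-[(TBS-oxy)methyl]-2-methyl-7-(tributylstannyl)hepta-2,6-dien-1-ol | OC/C(C)=C/CC/C(=C/[Sn](CCCC)(CCCC)CCCC)CO[Si](C)(C)C(C)(C)C
F2 | step 7 | (1Z,5E)-7-bromo-6-methyl-2-[(TBS-oxy)methyl]-1-(tributylstannyl)hepta-1,5-diene | BrC/C(C)=C/CC/C(=C/[Sn](CCCC)(CCCC)CCCC)CO[Si](C)(C)C(C)(C)C
F3 | step 7 | tert-butyl{[(2E,6E)-2,6-dimethyl-8-(phenylsulfonyl)octa-2,6-dien-1-yl]oxy}dimethylsilane | CC(C)(C)[Si](C)(C)OC/C(C)=C/CC/C(C)=C/CS(=O)(=O)c1ccccc1
F4 | step 7 | (2E,6E,10E,14Z)-1-(TBS-oxy)-14-[(TBS-oxy)methyl]-2,6,10-trimethyl-8-(phenylsulfonyl)-15-(tributylstannyl)pentadeca-2,6,10,14-tetraene (both epimers at C-8) | CC(C)(C)[Si](C)(C)OC/C(C)=C/CC/C(C)=C/C(C/C(C)=C/CC/C(=C/[Sn](CCCC)(CCCC)CCCC)CO[Si](C)(C)C(C)(C)C)S(=O)(=O)c1ccccc1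
F5 | step 7 | (2E,6E,10E,14Z)-1-(TBS-oxy)-14-[(TBS-oxy)methyl]-2,6,10-trimethyl-15-(tributylstannyl)pentadeca-2,6,10,14-tetraene | CC(C)(C)[Si](C)(C)OC/C(C)=C/CC/C(C)=C/CC/C(C)=C/CC/C(=C/[Sn](CCCC)(CCCC)CCCC)CO[Si](C)(C)C(C)(C)C
F6 | step 12 | (2R,4Z,8E,12E,16E)-18-(TBS-oxy)-5-[(TBS-oxy)methyl]-2-hydroxy-N-methoxy-N,9,13,17-tetramethyloctadeca-4,8,12,16-tetraenamide | CC(C)(C)[Si](C)(C)OC/C(C)=C/CC/C(C)=C/CC/C(C)=C/CC/C(=C/C[C@@H](O)C(=O)N(C)OC)CO[Si](C)(C)C(C)(C)C
F7 | step 12 | tributyl{[(4-methoxybenzyl)oxy]methyl}stannane | CCCC[Sn](CCCC)(CCCC)COCc1ccc(OC)cc1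
F8 | step 12 | (3R,5Z,9E,13E,17E)-19-(TBS-oxy)-6-[(TBS-oxy)methyl]-3-hydroxy-1-[(4-methoxybenzyl)oxy]-10,14,18-trimethylnonadeca-5,9,13,17-tetraen-2-one | CC(C)(C)[Si](C)(C)OC/C(C)=C/CC/C(C)=C/CC/C(C)=C/CC/C(=C/C[C@@H](O)C(=O)COCc1ccc(OC)cc1)CO[Si](C)(C)C(C)(C)C
F9 | step 12 | (5R)-4-{[(4-methoxybenzyl)oxy]methyl}-5-(side chain A)furan-2(5H)-one | CC(C)(C)[Si](C)(C)OC/C(C)=C/CC/C(C)=C/CC/C(C)=C/CC/C(=C/C[C@H]1OC(=O)C=C1COCc1ccc(OC)cc1)CO[Si](C)(C)C(C)(C)C
F10 | step 10 | prop-2-en-1-yl (2R,4Z,8E,12E,16E)-18-(TBS-oxy)-5-[(TBS-oxy)methyl]-2-hydroxy-9,13,17-trimethyloctadeca-4,8,12,16-tetraenoate | CC(C)(C)[Si](C)(C)OC/C(C)=C/CC/C(C)=C/CC/C(C)=C/CC/C(=C/C[C@@H](O)C(=O)OCC=C)CO[Si](C)(C)C(C)(C)C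
F11 | step 10 | (5R)-4-(prop-2-en-1-yloxy)-5-(side chain A)furan-2(5H)-one | CC(C)(C)[Si](C)(C)OC/C(C)=C/CC/C(C)=C/CC/C(C)=C/CC/C(=C/C[C@H]1OC(=O)C=C1OCC=C)CO[Si](C)(C)C(C)(C)C
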